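The ratio of catalyst between Wednesday's flask and Thursday's run is 1.54, and we ask what that ratio buys at each end of a run.

common to all: solid substrate 0.020 M; gas phase 1.2 mM (held)
- Wednesday's: catalyst 0.20 mM; the very flask that is asked about, followed so far
- Thursday's: catalyst 0.13 mM; run made earlier
- flask: catalyst 0.20 mM; time 50 min

| run | time / min | product / % |
|---|---|---|
| Wednesday's | 0.833 | 1.8 |
| Wednesday's | 1.50 | 4.7 |
| Wednesday's | 2.50 | 9.4 |
| Wednesday's | 3.00 | 11.6 |
| Wednesday's | 4.00 | 15.6 |
| Thursday's | 3.00 | 10.1 |
| Thursday's | 5.00 | 17.3 |
| Thursday's | 10.0 | 40.0 |
| Thursday's | 20.0 | 61.8 |
| Thursday's | 40.0 | 61.8 |

(readings scatter by 0.5 percentage points)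

- solid substrate is a solid; its amount is given per volume of the solution
- the analysis behind the earlier runs scatters by 0.5 percentage points, standard deviation
- at the start none of the gas phase is in solution
- at the start none of the solid substrate is in solution

- north-west: doubling the transfer coefficient of the gas phase, all else as stated
- south: doubling the amount of catalyst, all else as stated
- north: doubling the saturation concentration of gas phase, all else as stated
- south-west: doubling the dissolution coefficient of the solid substrate, all else as stated

- amount of product at 50 min, in percent of the solid substrate charged
- the change that raises the amount of product at 50 min, in percent of the solid substrate charged most ("none" if none brings more than 2 percentage points) (north-west / south / north / south-west / none)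
- amount of product at 50 min, in percent of the solid substrate charged, after south

The bench rule counts turnovers. Thursday's run stands at 61.8% at both 20.0 min and 40.0 min, which is 95.1 product per catalyst, and the rule lets product follow the catalyst charge. Its border shows at the early end. At 3.00 min Wednesday's flask reads 11.6% against 10.1% in Thursday's run, a ratio of 1.15 as read, which is less than the catalyst ratio. So we do not trust proportion at the late end either.

Our own reckoning takes the flat stop as the end of the charge, with 38.2% of it on a route that makes no product. We carry the loss ratio, charge lost per charge turned into product at the stop, the inverse of a selectivity factor. As a rough assumption of our own, not a law, we let this ratio go inversely with catalyst: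

Thursday's run: loss ratio = 38.2% / 61.8% = 0.618

Wednesday's flask: 0.618 / 1.54 = 0.402, so product = 71.3%

After south: 0.201, so product = 83.3%

The forecast differs: “the stop looks like catalyst exhaustion”. It gives 94% (range 82% to 99%), names south as the best change, and gives 99.5% after it (range 93% to 100%).

The flask gives 68.7%, and 78.5% after south; the best change is north, worth 21 percentage points against 9.8 points for south.

    gas phase ⇌ dissolved gas, rate k1*(csat - [dissolved gas]) (kL = 1.51 /min)
    starting material + dissolved gas + catalyst → catalyst + product (k = 65200 /M²/s)
    solid substrate ⇌ starting material, rate k3*(cs3 - [starting material]) while solid is left; crystals form when [starting material] > cs3 (solubility = 9.50 mM, k = 0.230 /min)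
    2 starting material → homo dimer (k = 43.3 /M/min)

At 50.0 min the flask holds 31.3% of the solid substrate charged as homo dimer, with its catalyst at 100% of the catalyst charged. Its loss ratio comes to 0.455 against the 0.402 reckoned. After south the loss ratio comes to 0.274 against the 0.201 reckoned.

(All runs were generated by integration for substances that don't exist; the scatter is artificial.)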